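The synthesis rests on disconnecting the C4–C5 bond (labdane numbering). C4 is flanked by the C3 ketone and the C19 lactone carbonyl, and it is attached to C5 on the same face of ring B as the lactone oxygen on C6. Ring A and the γ-lactone therefore share this one bond, and without it their perimeter is a single nine-membered ring. The precursor is that ring: an α-diazo β-keto lactone spanning C10 and O6 of a fully configured ring B whose C9 ketone is a dimethyl ketal. A rhodium carbenoid at C4 inserts across the ring into the equatorial C5–H, closing ring A and the lactone and setting C4 and C5 in one operation.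

Key step: step 10

Remarks on the design (labdane numbering throughout; α/β as in the target drawn with C20 up):
- Precursor: the C9 dimethyl ketal is kept through the key step because it leaves no C–H on C9 and stops C8 from epimerising. What the precursor needs beyond this is a secure 8α (equatorial) methyl, since that group decides the ring-B chair on which the insertion depends. C8 is therefore set first by catalyst control, and C10 and C6 follow from it by substrate control.
- The ketal must sit on the ring carbonyl that is flanked by the substituted carbons (C9). Ketalising a 2,6-disubstituted quinone would mask the other carbonyl, so the monoketal is made by oxidising a 4-methoxyphenol.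
- After the key step the C3 ketone is less hindered than the C9 ketone. The alkyne is therefore added while the β-keto lactone is masked as its enolate, and C4 is methylated afterwards.
- Nothing in the decalin can control C13, so it is brought in as a stereocentre of the alkyne.
- Assumptions: 5-hydroxy-2-methoxybenzaldehyde and 2-bromoprop-2-en-1-ol are catalogue compounds; the senses of induction in steps 4 and 13 follow the usual models and would be confirmed on the first run.

Step 1
Reactants: 1 5-hydroxy-2-methoxybenzaldehyde; 2 methyl (triphenylphosphoranylidene)acetate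
Product: 3 methyl (E)-3-(5-hydroxy-2-methoxyphenyl)prop-2-enoate
Conditions: PhMe, 80 °C
Reagents that add atoms: none
Why: Wittig olefination with a stabilised ylide tolerates the free phenol and gives the E-cinnamate that supplies C2 and C3.

Step 2
Reactants: 3 methyl (E)-3-(5-hydroxy-2-methoxyphenyl)prop-2-enoate
Product: 4 methyl 3-(5-hydroxy-2-methoxyphenyl)propanoate
Conditions: H2 (1 atm), Pd/C, EtOAc, 23 °C
Reagents that add atoms: none
Why: Catalytic hydrogenation of the cinnamate C=C leaves the arene and ester untouched.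

Step 3
Reactants: 4 methyl 3-(5-hydroxy-2-methoxyphenyl)propanoate
Product: 5 methyl 3-(6,6-dimethoxy-3-oxocyclohexa-1,4-dien-1-yl)propanoate
Conditions: PhI(OAc)2, MeOH, 0 °C
Reagents that add atoms: methanol, CO
Why: Oxidative dearomatisation of a 4-methoxyphenol in methanol gives the quinone monoketal with the ketal on the former anisole carbon (C9), next to the chain-bearing C10.

Step 4
Reactants: 5 methyl 3-(6,6-dimethoxy-3-oxocyclohexa-1,4-dien-1-yl)propanoate
Product: 6 methyl 3-[(5R)-6,6-dimethoxy-5-methyl-3-oxocyclohex-1-en-1-yl]propanoate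
Conditions: Me2Zn, Cu(OTf)2 (2 mol%), (S,R,R)-BINOL bis(1-phenylethyl)amine phosphoramidite (4 mol%; its mirror image if the sense proves opposite), PhMe, −25 °C; aq. NH4Cl
Reagents that add atoms: dimethylzinc, C[Zn]C
Why: Copper-catalysed asymmetric conjugate addition of a dialkylzinc to a quinone monoketal occurs only at the unsubstituted enone, and the ligand selects the face so that C8 should form as the 8α-methyl (R) centre; the adduct is kept away from acid because it can aromatise by loss of methanol.

Step 5
Reactants: 6 methyl 3-[(5R)-6,6-dimethoxy-5-methyl-3-oxocyclohex-1-en-1-yl]propanoate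
Product: 8 methyl 3-[(1S,3R)-2,2-dimethoxy-1,3-dimethyl-5-oxocyclohexyl]propanoate, via silyl enol ether 7 (not isolated)
Conditions: Me2CuLi (from MeLi, CuI), Me3SiCl, THF, −78 → −30 °C; then K2CO3 (cat.), MeOH, 0 °C
Reagents that add atoms: lithium dimethylcuprate, [Li+].C[Cu-]C
Why: In this silyl-chloride-accelerated organocuprate conjugate addition to a 5-substituted cyclohexenone, methyl enters axially and trans to the C8 methyl, making C10 quaternary with C20 trans to C17, while silylation keeps the enolate from attacking the chain ester.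

Step 6
Reactants: 8 methyl 3-[(1S,3R)-2,2-dimethoxy-1,3-dimethyl-5-oxocyclohexyl]propanoate
Product: 9 methyl 3-[(1S,3R,5R)-5-hydroxy-2,2-dimethoxy-1,3-dimethylcyclohexyl]propanoate
Conditions: LiBH(s-Bu)3, THF, −78 °C; aq. NH4Cl
Reagents that add atoms: none
Why: In this bulky-hydride reduction the ketone sits in the chair with C20 axial, so hydride can only arrive equatorially and the alcohol should be axial and cis to C20 (6β), with the ester inert at −78 °C.

Step 7
Reactants: 9 methyl 3-[(1S,3R,5R)-5-hydroxy-2,2-dimethoxy-1,3-dimethylcyclohexyl]propanoate; 10 tert-butyl acetate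
Product: 11 tert-butyl 5-[(1S,3R,5R)-5-hydroxy-2,2-dimethoxy-1,3-dimethylcyclohexyl]-3-oxopentanoate
Conditions: LiN(i-Pr)2 and 10 (4 equiv each), THF, −78 → −20 °C; aq. NH4Cl
Reagents that add atoms: none
Why: Crossed Claisen condensation of the acetate enolate with the methyl ester adds C4 and C19; excess enolate covers the free hydroxyl and the acidic product.

Step 8
Reactants: 11 tert-butyl 5-[(1S,3R,5R)-5-hydroxy-2,2-dimethoxy-1,3-dimethylcyclohexyl]-3-oxopentanoate
Product: 13 nine-membered β-keto lactone (9,9-dimethoxy-3-oxo-4,5-seco-11,12,13,14,15,16,18-heptanorlabdan-19,6β-olide), via acylketene 12 (not isolated)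
Conditions: PhMe, 110 °C, slow addition to ≤1 mM
Reagents that add atoms: none
Why: Thermolysis of a tert-butyl β-keto ester releases tert-butanol and an acylketene that the axial C6 hydroxyl traps intramolecularly (acylketene macrolactonisation, a method known for medium rings).

Step 9
Reactants: 13 nine-membered β-keto lactone
Product: 14 4-diazo-9,9-dimethoxy-3-oxo-4,5-seco-11,12,13,14,15,16,18-heptanorlabdan-19,6β-olide
Conditions: 4-AcNHC6H4SO2N3, Et3N, MeCN, 0 → 23 °C
Reagents that add atoms: 4-acetamidobenzenesulfonyl azide, CC(=O)Nc1ccc(cc1)S(=O)(=O)N=[N+]=[N-]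
Why: Regitz diazo transfer to the active methylene between the ketone and the lactone carbonyl.

Step 10
Reactants: 14 4-diazo-9,9-dimethoxy-3-oxo-4,5-seco-11,12,13,14,15,16,18-heptanorlabdan-19,6β-olide
Product: 15 9,9-dimethoxy-3-oxo-11,12,13,14,15,16,18-heptanorlabdan-19,6β-olide (4α-H, 5α-H, 8α-Me, 10β-Me)
Conditions: Rh2(OAc)4 (2 mol%), CH2Cl2, 40 °C, slow addition
Reagents that add atoms: none
Why: Proposed new method: Rh2(OAc)4 expels N2 from 14 to give an electrophilic acceptor/acceptor rhodium carbenoid at C4, which inserts into the transannular equatorial C5–Hβ through a concerted, asynchronous three-centre transition state with retention at C5; the closest known reaction types are the 1,5 C–H insertion of diazoacetoacetate esters to γ-lactones, the cyclisation of α-diazo β-keto esters to cycloalkanones and transannular carbene C–H insertion in medium rings. The single new C4–C5 bond closes the γ-lactone as a 1,5-insertion counted through the ester oxygen (O6–C19–C4) and ring A as a 1,6-insertion counted through the ketone arm (C10–C1–C2–C3–C4), both by partition of the nine-membered ring. C5 is controlled by which hydrogen is replaced: the equatorial β-H is gauche to both the axial O6 and the equatorial C1, so the lactone is cis-fused and the A/B junction trans, whereas the axial α-H is anti to O6 and cannot give a five-membered lactone. C4 can only carry C19 on the β-face of ring A to bridge to O6, and its remaining hydrogen is acidic and is replaced in step 19. Site selectivity is secured by the substrate: quaternary C10 removes the usual five-ring insertion on the ketone side, the ketal leaves no C–H on C9, the C10 anchor keeps C4 over C5 and away from C7, and the equatorial 8α-methyl holds ring B in the chair with axial O6; the C20 methyl C–H bonds and the C6–H (β-lactone) remain as competitors and are intrinsically slower.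

Step 11
Reactants: 15 9,9-dimethoxy-3-oxo-11,12,13,14,15,16,18-heptanorlabdan-19,6β-olide
Product: 16 3,9-dioxo-11,12,13,14,15,16,18-heptanorlabdan-19,6β-olide
Conditions: 1 M HCl, THF, 23 °C
Reagents that add atoms: water, O
Why: Acid hydrolysis of the hindered dimethyl ketal; the γ-lactone is stable to dilute acid and the equatorial 8α-methyl is also the thermodynamic configuration beside the new ketone.

Step 12
Reactants: 17 2-bromoprop-2-en-1-ol; 18 ethynyltrimethylsilane
Product: 19 2-methylidene-4-(trimethylsilyl)but-3-yn-1-ol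
Conditions: Pd(PPh3)2Cl2 (2 mol%), CuI (4 mol%), i-Pr2NH, THF, 23 °C
Reagents that add atoms: none
Why: Sonogashira coupling of a vinyl bromide with a terminal alkyne assembles C11–C14 and C16.

Step 13
Reactants: 19 2-methylidene-4-(trimethylsilyl)but-3-yn-1-ol
Product: 20 [(2R)-2-[(trimethylsilyl)ethynyl]oxiran-2-yl]methanol
Conditions: Ti(Oi-Pr)4, D-(−)-diisopropyl tartrate, t-BuOOH, 4 Å MS, CH2Cl2, −20 °C
Reagents that add atoms: tert-butyl hydroperoxide, CC(C)(C)OO
Why: Sharpless asymmetric epoxidation of a 2-substituted allylic alcohol; the D-tartrate should give the (R)-epoxide, which fixes C13.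

Step 14
Reactants: 20 [(2R)-2-[(trimethylsilyl)ethynyl]oxiran-2-yl]methanol; 21 1,3-dithiane
Product: 22 (2R)-2-(1,3-dithian-2-ylmethyl)-4-(trimethylsilyl)but-3-yne-1,2-diol
Conditions: 21, n-BuLi (2.4 equiv), THF, −30 °C; then 20, −30 → 0 °C; aq. NH4Cl
Reagents that add atoms: none
Why: Corey–Seebach umpolung: 2-lithio-1,3-dithiane opens the epoxide at its CH2 terminus, so C13 is untouched and C15 arrives at the aldehyde oxidation level.

Step 15
Reactants: 22 (2R)-2-(1,3-dithian-2-ylmethyl)-4-(trimethylsilyl)but-3-yne-1,2-diol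
Product: 23 (3R)-5-methoxy-3-[(trimethylsilyl)ethynyl]oxolan-3-ol (both anomers)
Conditions: PhI(O2CCF3)2, MeOH/CH2Cl2, 0 → 23 °C
Reagents that add atoms: methanol, CO
Why: Oxidative dithiane cleavage in methanol; the primary C16 hydroxyl and methanol capture the oxocarbenium ion as the five-membered cyclic methyl acetal, which ties up the C16 oxygen.

Step 16
Reactants: 23 (3R)-5-methoxy-3-[(trimethylsilyl)ethynyl]oxolan-3-ol
Product: 24 triethyl{[(3R)-5-methoxy-3-[(trimethylsilyl)ethynyl]oxolan-3-yl]oxy}silane
Conditions: Et3SiCl, imidazole, DMAP (cat.), DMF, 40 °C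
Reagents that add atoms: chlorotriethylsilane, CC[Si](Cl)(CC)CC
Why: Silylation of the tertiary alcohol, so that the C9 hydroxyl is the only free one when the alkyne is rearranged in step 20.

Step 17
Reactants: 24 triethyl{[(3R)-5-methoxy-3-[(trimethylsilyl)ethynyl]oxolan-3-yl]oxy}silane
Product: 25 triethyl{[(3R)-3-ethynyl-5-methoxyoxolan-3-yl]oxy}silane
Conditions: K2CO3, MeOH, 23 °C
Reagents that add atoms: none
Why: Methoxide-mediated protodesilylation of the alkynylsilane; the tertiary triethylsilyl ether and the acetal survive.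

Step 18
Reactants: 16 3,9-dioxo-11,12,13,14,15,16,18-heptanorlabdan-19,6β-olide; 25 triethyl{[(3R)-3-ethynyl-5-methoxyoxolan-3-yl]oxy}silane
Product: 27 (13R)-9β-hydroxy-15-methoxy-3-oxo-13-(triethylsilyloxy)-15,16-epoxy-18-norlabd-11-yn-19,6β-olide, via lithium enolate 26 (not isolated)
Conditions: 16, LiN(SiMe3)2 (1.05 equiv), THF, −78 °C; then lithium acetylide of 25 (n-BuLi), −78 → 0 °C; aq. NH4Cl
Reagents that add atoms: none
Why: 1,2-Addition of a lithium acetylide to the hindered C9 ketone while the β-keto lactone is masked as its enolate, so that the C3 carbonyl and the lactone are inert; axial attack from the α-face is expected, which is immaterial because C9 becomes trigonal in step 20.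

Step 19
Reactants: 27 (13R)-9β-hydroxy-15-methoxy-3-oxo-13-(triethylsilyloxy)-15,16-epoxy-18-norlabd-11-yn-19,6β-olide
Product: 28 (13R)-9β-hydroxy-15-methoxy-3-oxo-13-(triethylsilyloxy)-15,16-epoxylabd-11-yn-19,6β-olide
Conditions: K2CO3, MeI, acetone, 40 °C
Reagents that add atoms: iodomethane, CI
Why: C-Alkylation of the β-keto lactone enolate; methyl can only enter on the α-face because C19 is tied to O6 on the β-face, giving quaternary C4 with C18 α.

Step 20
Reactants: 28 (13R)-9β-hydroxy-15-methoxy-3-oxo-13-(triethylsilyloxy)-15,16-epoxylabd-11-yn-19,6β-olide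
Product: 31 (13S)-9α,13:15,16-diepoxy-15-methoxy-3,12-dioxolabdan-19,6β-olide, via enone 29 (not isolated), via hydroxy enone 30 (not isolated)
Conditions: MoO2(acac)2, AuCl(PPh3), AgOTf (5 mol% each), PhMe, 23 °C; then CSA, MeOH, 23 → 40 °C
Reagents that add atoms: none
Why: Meyer–Schuster rearrangement through the molybdate ester of the only free hydroxyl (C9) puts the carbonyl on C12, then acid removes the silyl ether and the C13 hydroxyl closes the furanone by 5-endo oxa-Michael addition to the tertiary, cation-like C9, oxygen entering axially on the α-face anti to the C20 methyl, which sets C9.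

Step 21
Reactants: 31 (13S)-9α,13:15,16-diepoxy-15-methoxy-3,12-dioxolabdan-19,6β-olide
Product: 32 (13S)-9α,13:15,16-diepoxy-15-hydroxy-3,12-dioxolabdan-19,6β-olide
Conditions: AcOH/THF/H2O (3:1:1), 40 °C
Reagents that add atoms: water, O
Why: Mild hydrolysis of the furanosidic methyl acetal to the lactol, in acid too weak to reopen the tertiary spiro ether.

Step 22
Reactants: 32 (13S)-9α,13:15,16-diepoxy-15-hydroxy-3,12-dioxolabdan-19,6β-olide
Product: 34 (13S)-9α,13:15,16-diepoxy-3,12-dioxolabd-14-en-19,6β-olide (CNP0143138.1), via lactol mesylate 33 (not isolated)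
Conditions: MsCl, Et3N, CH2Cl2, −40 → 23 °C
Reagents that add atoms: none
Why: Mesylation of the lactol and amine-induced elimination, the standard dehydration of 2-deoxy lactols to cyclic enol ethers; only C14 carries β-hydrogens, so the C14=C15 enol ether should form under non-acidic conditions that the product tolerates.

Compound list
1 | 5-hydroxy-2-methoxybenzaldehyde | COc1ccc(O)cc1C=O | starting material
2 | methyl (triphenylphosphoranylidene)acetate | COC(=O)C=P(c1ccccc1)(c1ccccc1)c1ccccc1 | starting material
3 | methyl (E)-3-(5-hydroxy-2-methoxyphenyl)prop-2-enoate | COC(=O)/C=C/c1cc(O)ccc1OC | intermediate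
4 | methyl 3-(5-hydroxy-2-methoxyphenyl)propanoate | COC(=O)CCc1cc(O)ccc1OC | intermediate
5 | methyl 3-(6,6-dimethoxy-3-oxocyclohexa-1,4-dien-1-yl)propanoate | COC(=O)CCC1=CC(=O)C=CC1(OC)OC | intermediate
6 | methyl 3-[(5R)-6,6-dimethoxy-5-methyl-3-oxocyclohex-1-en-1-yl]propanoate | C[C@@H]1CC(=O)C=C(CCC(=O)OC)C1(OC)OC | intermediate
7 | methyl 3-[(1S,5R)-6,6-dimethoxy-1,5-dimethyl-3-(trimethylsilyloxy)cyclohex-2-en-1-yl]propanoate | C[C@@H]1CC(O[Si](C)(C)C)=C[C@](C)(CCC(=O)OC)C1(OC)OC | intermediate
8 | methyl 3-[(1S,3R)-2,2-dimethoxy-1,3-dimethyl-5-oxocyclohexyl]propanoate | C[C@@H]1CC(=O)C[C@](C)(CCC(=O)OC)C1(OC)OC | intermediate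
9 | methyl 3-[(1S,3R,5R)-5-hydroxy-2,2-dimethoxy-1,3-dimethylcyclohexyl]propanoate | C[C@@H]1C[C@@H](O)C[C@](C)(CCC(=O)OC)C1(OC)OC | intermediate
10 | tert-butyl acetate | CC(=O)OC(C)(C)C | starting material
11 | tert-butyl 5-[(1S,3R,5R)-5-hydroxy-2,2-dimethoxy-1,3-dimethylcyclohexyl]-3-oxopentanoate | C[C@@H]1C[C@@H](O)C[C@](C)(CCC(=O)CC(=O)OC(C)(C)C)C1(OC)OC | intermediate
12 | acylketene from 11 (3-oxopent-1-en-1-one chain on C10) | C[C@@H]1C[C@@H](O)C[C@](C)(CCC(=O)C=C=O)C1(OC)OC | intermediate
13 | nine-membered β-keto lactone, 9,9-dimethoxy-3-oxo-4,5-seco-11,12,13,14,15,16,18-heptanorlabdan-19,6β-olide | C[C@@H]1C[C@H]2OC(=O)CC(=O)CC[C@@](C)(C2)C1(OC)OC | intermediate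
14 | 4-diazo-9,9-dimethoxy-3-oxo-4,5-seco-11,12,13,14,15,16,18-heptanorlabdan-19,6β-olide | C[C@@H]1C[C@H]2OC(=O)C(=[N+]=[N-])C(=O)CC[C@@](C)(C2)C1(OC)OC | intermediate
15 | 9,9-dimethoxy-3-oxo-11,12,13,14,15,16,18-heptanorlabdan-19,6β-olide (4α-H, 5α-H) | C[C@@H]1C[C@H]2OC(=O)[C@H]3C(=O)CC[C@@](C)([C@@H]23)C1(OC)OC | intermediate
16 | 3,9-dioxo-11,12,13,14,15,16,18-heptanorlabdan-19,6β-olide | C[C@@H]1C[C@H]2OC(=O)[C@H]3C(=O)CC[C@@](C)([C@@H]23)C1=O | intermediate
17 | 2-bromoprop-2-en-1-ol | OCC(Br)=C | starting material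
18 | ethynyltrimethylsilane | C#C[Si](C)(C)C | starting material
19 | 2-methylidene-4-(trimethylsilyl)but-3-yn-1-ol | OCC(=C)C#C[Si](C)(C)C | intermediate
20 | [(2R)-2-[(trimethylsilyl)ethynyl]oxiran-2-yl]methanol | OC[C@]1(C#C[Si](C)(C)C)CO1 | intermediate
21 | 1,3-dithiane | C1CSCSC1 | starting material
22 | (2R)-2-(1,3-dithian-2-ylmethyl)-4-(trimethylsilyl)but-3-yne-1,2-diol | OC[C@@](O)(CC1SCCCS1)C#C[Si](C)(C)C | intermediate
23 | (3R)-5-methoxy-3-[(trimethylsilyl)ethynyl]oxolan-3-ol | COC1C[C@@](O)(C#C[Si](C)(C)C)CO1 | intermediate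
24 | triethyl{[(3R)-5-methoxy-3-[(trimethylsilyl)ethynyl]oxolan-3-yl]oxy}silane | COC1C[C@@](O[Si](CC)(CC)CC)(C#C[Si](C)(C)C)CO1 | intermediate
25 | triethyl{[(3R)-3-ethynyl-5-methoxyoxolan-3-yl]oxy}silane | COC1C[C@@](O[Si](CC)(CC)CC)(C#C)CO1 | intermediate
26 | lithium C3–C4 enolate of 16 | [Li+].C[C@@H]1C[C@H]2OC(=O)C3=C([O-])CC[C@@](C)([C@@H]23)C1=O | intermediate
27 | (13R)-9β-hydroxy-15-methoxy-3-oxo-13-(triethylsilyloxy)-15,16-epoxy-18-norlabd-11-yn-19,6β-olide | C[C@@H]1C[C@H]2OC(=O)[C@H]3C(=O)CC[C@@](C)([C@@H]23)[C@]1(O)C#C[C@]4(O[Si](CC)(CC)CC)CC(OC)OC4 | intermediate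
28 | (13R)-9β-hydroxy-15-methoxy-3-oxo-13-(triethylsilyloxy)-15,16-epoxylabd-11-yn-19,6β-olide | C[C@@H]1C[C@H]2OC(=O)[C@@]3(C)C(=O)CC[C@@](C)([C@@H]23)[C@]1(O)C#C[C@]4(O[Si](CC)(CC)CC)CC(OC)OC4 | intermediate
29 | (13S)-15-methoxy-3,12-dioxo-13-(triethylsilyloxy)-15,16-epoxylabd-9(11)-en-19,6β-olide (C12 cis to C8) | C[C@@H]1C[C@H]2OC(=O)[C@@]3(C)C(=O)CC[C@@](C)([C@@H]23)/C1=C/C(=O)[C@]4(O[Si](CC)(CC)CC)CC(OC)OC4 | intermediate
30 | (13S)-13-hydroxy-15-methoxy-3,12-dioxo-15,16-epoxylabd-9(11)-en-19,6β-olide | C[C@@H]1C[C@H]2OC(=O)[C@@]3(C)C(=O)CC[C@@](C)([C@@H]23)/C1=C/C(=O)[C@]4(O)CC(OC)OC4 | intermediate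
31 | (13S)-9α,13:15,16-diepoxy-15-methoxy-3,12-dioxolabdan-19,6β-olide | C[C@@H]1C[C@H]2OC(=O)[C@@]3(C)C(=O)CC[C@@](C)([C@@H]23)[C@@]12CC(=O)[C@@]1(CC(OC)OC1)O2 | intermediate
32 | (13S)-9α,13:15,16-diepoxy-15-hydroxy-3,12-dioxolabdan-19,6β-olide | C[C@@H]1C[C@H]2OC(=O)[C@@]3(C)C(=O)CC[C@@](C)([C@@H]23)[C@@]12CC(=O)[C@@]1(CC(O)OC1)O2 | intermediate
33 | 15-O-methanesulfonate of 32 | C[C@@H]1C[C@H]2OC(=O)[C@@]3(C)C(=O)CC[C@@](C)([C@@H]23)[C@@]12CC(=O)[C@@]1(CC(OS(C)(=O)=O)OC1)O2 | intermediate
34 | (13S)-9α,13:15,16-diepoxy-3,12-dioxolabd-14-en-19,6β-olide | C[C@@H]1C[C@H]2OC(=O)[C@@]3(C)C(=O)CC[C@@](C)([C@@H]23)[C@@]12CC(=O)[C@@]1(C=COC1)O2 | target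

Total step count: 22. Longest linear sequence: 16 (steps 1–11 and 18–22); the alkyne 25 is made in 6 steps (12–17).

Steps most likely to fail

1. Step 10 (carries the new-method label). The carbenoid may be consumed by a competing path: insertion into a C20 methyl C–H or the C6–H, reaction from the flipped ring-B chair (cis A/B junction), or carbene dimerisation if the transannular geometry is not reached. Fallback by classical enolate chemistry, setting out from 7 (isolated by non-aqueous work-up instead of being cleaved) and returning at 15. MeLi regenerates the regiodefined C5 enolate, which is alkylated with methyl bromoacetate (THF/DMPU). DBU then equilibrates C5 so that the new arm is equatorial (β), giving the keto diester F1. LiBH(s-Bu)3 reduces C6 from the equatorial side, and the axial 6β-alkoxide closes onto the neighbouring ester to give the cis-fused γ-lactone ester F2. LiN(SiMe3)2 deprotonates the lactone α-carbon (C4, the most acidic C–H), which attacks the chain ester in a Dieckmann condensation that forms ring A and delivers 15.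

2. Step 8. Closure of the strained, bridged nine-membered ring may be slower than intermolecular trapping of the acylketene, leading to oligomers. Fallback that closes the ring at C3–C4 instead of at the ester oxygen, setting out from 9 and returning at 13. i-Bu2AlH (−78 °C) takes the ester to the hydroxy aldehyde F3. Bromoacetyl bromide/pyridine gives the bromoacetate F4. SmI2 under high dilution effects a samarium-templated intramolecular Reformatsky reaction to the nine-membered β-hydroxy lactone F5. IBX oxidation gives 13.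

3. Step 20. The rearrangement may stall at the very hindered tertiary C9 alcohol or divert to elimination towards C8, and the 5-endo closure may be slow. Fallback that reaches the same ring through an aldol-type intermediate, setting out from 28 and returning at 31. Ruthenium-catalysed trans-hydrosilylation ([Cp*Ru(MeCN)3]PF6, BnMe2SiH) places silicon on C12, distal to the free C9 hydroxyl, giving the vinylsilane F6. Tamao–Fleming oxidation (TBAF; then H2O2, KHCO3) gives the β-hydroxy ketone F7 with the C13 silyl ether also removed. CSA in MeOH ionises the tertiary C9 alcohol and the C13 hydroxyl closes the furanone to 31.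

Further compounds
F1 | step 10 | keto diester, methyl 3-[2,2-dimethoxy-6-(2-methoxy-2-oxoethyl)-1,3-dimethyl-5-oxocyclohexyl]propanoate (C4 arm 5β) | C[C@@H]1CC(=O)[C@@H](CC(=O)OC)[C@](C)(CCC(=O)OC)C1(OC)OC
F2 | step 10 | cis-fused γ-lactone ester (19,6β-olide with ring A open between C3 and C4) | C[C@@H]1C[C@H]2OC(=O)C[C@H]2[C@](C)(CCC(=O)OC)C1(OC)OC
F3 | step 8 | hydroxy aldehyde, 3-[(1S,3R,5R)-5-hydroxy-2,2-dimethoxy-1,3-dimethylcyclohexyl]propanal | C[C@@H]1C[C@@H](O)C[C@](C)(CCC=O)C1(OC)OC
F4 | step 8 | bromoacetate of F3 | C[C@@H]1C[C@@H](OC(=O)CBr)C[C@](C)(CCC=O)C1(OC)OC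
F5 | step 8 | nine-membered β-hydroxy lactone (3-hydroxy analogue of 13, both C3 epimers) | C[C@@H]1C[C@H]2OC(=O)CC(O)CC[C@@](C)(C2)C1(OC)OC
F6 | step 20 | C12 benzyldimethylsilyl vinylsilane from 28 | C[C@@H]1C[C@H]2OC(=O)[C@@]3(C)C(=O)CC[C@@](C)([C@@H]23)[C@]1(O)/C=C(\[Si](C)(C)Cc1ccccc1)[C@]4(O[Si](CC)(CC)CC)CC(OC)OC4
F7 | step 20 | 9β,13-dihydroxy-15-methoxy-3,12-dioxo-15,16-epoxylabdan-19,6β-olide | C[C@@H]1C[C@H]2OC(=O)[C@@]3(C)C(=O)CC[C@@](C)([C@@H]23)[C@]1(O)CC(=O)[C@]4(O)CC(OC)OC4
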